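## The problem

Target 21, (3R,6'R)-7,8-didehydro-β,ε-caroten-3-ol, is a C40 chain of eight E double bonds and one triple bond (C7' to C7) between two different rings. Ring ε (2,6,6-trimethylcyclohex-2-enyl) is bound through the stereocentre C6'. Ring β (4-hydroxy-2,6,6-trimethylcyclohex-1-enyl) is bound through C6 to the C7≡C8 triple bond. The segment C9 to C9' is C2-symmetric, so the joining problem is to put two different termini on a symmetric polyene without statistical mixtures. The two stereocentres, C3 (R, secondary carbinol) and C6' (R, a C–H allylic to both C4'=C5' and C7'=C8'), lie 22 bonds apart. Neither can control the other, and C6' must never meet a base or acid strong enough to move C4'=C5' into conjugation. Seven of the eight double bonds are thermodynamic problems: heat or iodine funnels their Z isomers to E. The eighth, C9=C10, is not. C8 carries no hydrogen, so 9Z costs nothing sterically, and any allyl anion or cation spanning C9–C11, or any late equilibration, erodes 9E. The finished polyene is sensitive to light, oxygen and Brønsted or Lewis acids, and it carries a free hydroxyl.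

The feature that opens the problem is the unit C7≡C8–C9(CH3)=C10H on C6 of ring β. It is a buta-1,3-diyne (C7 to C10) whose outer triple bond has taken up a methyl group at C9 and a carbon substituent at C10 on the same side. C6 is an sp2 carbon whose ketone precursor can enolise in one direction only, because C1 is quaternary.

## Retrosynthesis

**Cut 1 (C10–C11 and C9–CH3).** Target 21 is cut into hydroxy diyne 11, AlMe3 and the C26 heptaenyl iodide 19. Syn-methylmetalation of the terminal triple bond of 11 writes the C9 methyl and the 9E geometry kinetically. The alkenyl metal 20 is configurationally stable and is joined to 19 at a single bond between two preformed sp2 carbons. The neighbouring cut at C11=C12 (olefination) would place an allyl anion or cation across C9–C11 and give a new E/Z mixture that could not be corrected afterwards. The cut at C8–C9 would need the trisubstituted alkenyl halide from elsewhere. The precursors are a C13 ring diyne and a polyene that contains no enyne. The forward reaction must add only to the outer triple bond, with methyl at C9, and couple with retention.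

**Cut 2 (C11=C12).** Iodide 19 comes from the all-E C25 aldehyde 18 by one-carbon iodo-olefination. This keeps the C12 carbon at the aldehyde level until the last moment. The forward step must give the E-iodide without acid or base.

**Cut 3 (C11'=C12').** Aldehyde 18 comes from the E/Z mixture 17, which is cut into phosphonium salt 14 and the symmetric C10 dialdehyde 15. The Wittig step need not be stereoselective. The 11'Z isomer is a hindered cis-olefin, and ring ε tolerates iodine equilibration. The funnel is used here, before any enyne exists, so the scrambling that is fatal at C9=C10 is harmless at C9'=C10'. The forward step must olefinate one formyl group of 15 only, which the lower electrophilicity of the longer polyenal and an excess of 15 should secure.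

**Cut 4 (C10'–C11' and C–P).** Salt 14 comes from vinyl carbinol 13 and from (R)-α-ionone 12. Compound 12 already holds ring ε, C6' and the E-C7'=C8' bond. The forward steps are a 1,2-addition and an allylic transposition, and they must not ionise or deprotonate C6'.

**Cut 5 (C6–C7).** Diyne 11 comes from the bis-silylated compound 10, which is cut at the sp2–sp bond into enol triflate 6 and 1,4-bis(trimethylsilyl)buta-1,3-diyne 7. Acetylide addition to the ketone and dehydration was the neighbouring choice. It needs acid or a dehydrating agent next to the carbinol, whereas the triflate is regiospecific. The forward reaction must couple a hindered tetrasubstituted triflate with a diynyl metal.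

**Cut 6 (C–O triflate, C3–H).** Triflate 6 comes from silyl ether 4 and from (4R,6R)-actinol 3. The methyl-bearing stereocentre of 3 is erased on enolisation, so only the carbinol centre must be set. Actinol comes from achiral ketoisophorone 1 through an ene-reductase and a ketoreductase, which together create the C3 carbinol on an unbiased CH2–CO–CH2 unit.

## Roads not taken

Alternative 1: The most obvious plan is a double Wittig on dial 15, cutting both C11'=C12' and C11=C12. The forward key step would be the Wittig reaction of aldehyde 18 with the acetylenic C15 phosphonium salt A1. The ylide of A1 is an allyl anion across C9–C11 next to the triple bond, and making A1 from its allylic alcohol passes through the matching allyl cation. Both scramble 9E. The new C11=C12 bond forms as an E/Z mixture, and the heat or iodine that would correct it drives C9=C10 toward 9Z. The step count is about the same, but the route ends in an isomer separation on the C40 compound. The chosen plan forms no bond after the enyne that needs correction.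

Alternative 2: Cut C6–C7 by Sonogashira coupling of triflate 6 with commercial (E)-3-methylpent-2-en-4-yn-1-ol to give enynol A2, oxidise it to enynal A3, and close C11=C12 by Horner–Wadsworth–Emmons reaction with the C25 phosphonate A4. This takes 9E from a purchased alkene and keeps the anion off the enyne side. It needs three extra steps on a hexaene to turn 18 into A4 (reduction, a fragile polyenyl bromide, Arbuzov reaction). It still makes C11=C12 by an olefination that cannot be equilibrated afterwards, and it needs a final desilylation on the C40 compound. The chosen plan makes C10–C11 as a single bond with both geometries preset.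

Alternative 3: A temporary sulfur tether across C15/C15'. The C20 allylic bromide A6 and the C20 thiol A7 are joined through sulfur, oxidised to sulfone A5, and the central C15=C15' bond is made by Ramberg–Bäcklund extrusion of SO2. The hetero-union is inherently selective and the central bond forms intramolecularly. Each C20 half needs four or five steps and a labile retinyl-type halide. The enyne 9E geometry must still be made by other means. The halogenating strong base of the extrusion would act on a substrate with the C6' bis-allylic C–H and with allylic sulfone positions next to trisubstituted double bonds. The chosen plan is shorter and never exposes C6' to strong base.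

Key step: step 11

Assumption: (R)-α-ionone 12 is bought in high enantiomeric purity (natural grade); its purity sets that of C6', which no later step touches.

## Route

Step 1
Reactants: 1 ketoisophorone (2,6,6-trimethylcyclohex-2-ene-1,4-dione)
Product: 3 (4R,6R)-4-hydroxy-2,2,6-trimethylcyclohexan-1-one (actinol), via (6R)-levodione 2 (not isolated)
Conditions: ene-reductase (old yellow enzyme family), then ketoreductase (levodione reductase type), NADP+/NAD+ (cat.), glucose dehydrogenase, D-glucose, phosphate buffer pH 7, 30 °C
Reagents that add atoms: none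
Why: Two-enzyme asymmetric bioreduction: the flavin-dependent ene-reductase adds hydride and a proton anti across C2=C3 of 1 to give (6R)-2, and the ketoreductase then delivers hydride to one face of the unhindered C4 carbonyl only (C1 is shielded by three methyl groups), setting the carbinol as R; this carbon becomes C3 of the target, and the methyl-bearing centre is erased in step 3.

Step 2
Reactants: 3 (4R,6R)-actinol
Product: 4 (4R,6R)-2,2,6-trimethyl-4-[(triethylsilyl)oxy]cyclohexan-1-one
Conditions: Et3SiCl, imidazole, DMF, 0 °C to 23 °C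
Reagents that add atoms: chlorotriethylsilane, CC[Si](CC)(CC)Cl
Why: Standard silylation of a secondary alcohol; the triethylsilyl ether should survive LiN(iPr)2 and the zinc coupling and is later removed by the same fluoride that frees the alkyne.

Step 3
Reactants: 4 silyl ether
Product: 6 (4R)-2,6,6-trimethyl-4-[(triethylsilyl)oxy]cyclohex-1-en-1-yl trifluoromethanesulfonate, via lithium enolate 5 (not isolated)
Conditions: LiN(iPr)2, THF, −78 °C; PhNTf2, −78 °C to 0 °C
Reagents that add atoms: N-phenylbis(trifluoromethanesulfonimide), O=S(=O)(N(c1ccccc1)S(=O)(=O)C(F)(F)F)C(F)(F)F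
Why: Enol triflate formation: deprotonation can occur only at C6 because C2 is quaternary, so a single enolate 5 forms and is O-sulfonylated; the methyl-bearing stereocentre becomes sp2 (either epimer would converge here) and the silyloxy centre is untouched.

Step 4
Reactants: 6 enol triflate; 7 1,4-bis(trimethylsilyl)buta-1,3-diyne
Product: 10 triethyl{[(1R)-3,5,5-trimethyl-4-[4-(trimethylsilyl)buta-1,3-diyn-1-yl]cyclohex-3-en-1-yl]oxy}silane, via lithium (trimethylsilyl)butadiynide 8 (not isolated), via bromo[(trimethylsilyl)butadiynyl]zinc 9 (not isolated)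
Conditions: 7, MeLi·LiBr, THF, 23 °C; ZnBr2, 0 °C; then 6, Pd(PPh3)4 (5 mol %), THF, 23 °C to 45 °C
Reagents that add atoms: none
Why: MeLi·LiBr cleaves one C–Si bond of 7, transmetalation to zinc gives 9, and Negishi alkynylation of the alkenyl triflate forms the C6–C7 bond; the remaining Me3Si group keeps the diyne monomeric and isolable.

Step 5
Reactants: 10 bis-silylated diyne
Product: 11 (1R)-4-(buta-1,3-diyn-1-yl)-3,5,5-trimethylcyclohex-3-en-1-ol
Conditions: Bu4NF (2.2 equiv), THF, 0 °C, short contact; used at once as a solution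
Reagents that add atoms: none
Why: Fluoride cleaves the C(sp)–Si and the O–Si bond in one operation; short contact at 0 °C and immediate use should limit oligomerisation of the terminal diyne.

Step 6
Reactants: 12 (R)-α-ionone, (3E)-4-[(1R)-2,6,6-trimethylcyclohex-2-en-1-yl]but-3-en-2-one
Product: 13 (4E)-3-methyl-5-[(1R)-2,6,6-trimethylcyclohex-2-en-1-yl]penta-1,4-dien-3-ol (both C3 epimers)
Conditions: CH2=CHMgBr, THF, −20 °C to 0 °C; aq. NH4Cl
Reagents that add atoms: vinylmagnesium bromide, C=C[Mg]Br
Why: 1,2-Addition of the Grignard reagent to the enone carbonyl at low temperature; C6' is not involved, and the new carbinol centre is lost in step 7, so its configuration is immaterial.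

Step 7
Reactants: 13 vinyl carbinol
Product: 14 triphenyl{(2E,4E)-3-methyl-5-[(1R)-2,6,6-trimethylcyclohex-2-en-1-yl]penta-2,4-dien-1-yl}phosphonium bromide
Conditions: PPh3·HBr, MeOH, 23 °C; crystallisation
Reagents that add atoms: triphenylphosphine hydrobromide, [PH+](c1ccccc1)(c1ccccc1)c1ccccc1.[Br-]
Why: Ionisation of the tertiary bis-allylic alcohol and capture of the allyl cation by PPh3 at the primary terminus (SN1' phosphonium salt formation) gives the conjugated dienyl salt; C6' is not part of the cation, ring ε should not isomerise under this mild acid, and crystallisation should remove the 2Z isomer.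

Step 8
Reactants: 14 phosphonium bromide; 15 (2E,4E,6E)-2,7-dimethylocta-2,4,6-trienedial
Product: 17 (2E,4E,6E,10E,12E)-2,7,11-trimethyl-13-[(1R)-2,6,6-trimethylcyclohex-2-en-1-yl]trideca-2,4,6,8,10,12-hexaenal as 8E/8Z mixture, via phosphorus ylide 16 (not isolated)
Conditions: 15 (2 equiv), NaOMe, CH2Cl2/MeOH, 0 °C to 23 °C, slow addition of 14
Reagents that add atoms: none
Why: Wittig olefination of one formyl group of the symmetric dial with the semi-stabilised ylide 16; the first olefination lengthens the conjugation and lowers the electrophilicity of the remaining aldehyde, and 15 is in excess, so mono-olefination should dominate; the new double bond forms as an E/Z mixture that step 9 corrects.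

Step 9
Reactants: 17 C25 aldehyde, 8E/8Z mixture
Product: 18 (2E,4E,6E,8E,10E,12E)-2,7,11-trimethyl-13-[(1R)-2,6,6-trimethylcyclohex-2-en-1-yl]trideca-2,4,6,8,10,12-hexaenal
Conditions: I2 (2 mol %), heptane/CH2Cl2, 23 °C, diffuse light; crystallisation, mother liquor re-equilibrated
Reagents that add atoms: none
Why: Iodine-catalysed photo-equilibration through reversible iodine-atom addition; the 8Z isomer suffers the hindered-cis clash between the C7 methyl group and H10, so the equilibrium should lie on the all-E side and crystallisation drains it; no enyne is present yet, so nothing in the molecule prefers Z.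

Step 10
Reactants: 18 all-E C25 aldehyde
Product: 19 (1E,3E,5E,7E,9E,11E,13E)-1-iodo-3,8,12-trimethyl-14-[(1R)-2,6,6-trimethylcyclohex-2-en-1-yl]tetradeca-1,3,5,7,9,11,13-heptaene
Conditions: CHI3, CrCl2, THF/1,4-dioxane, 0 °C, dark; used promptly
Reagents that add atoms: iodoform, IC(I)I
Why: Takai iodo-olefination: the geminal dichromium species from CHI3 and CrCl2 adds to the aldehyde, and elimination from the β-oxido intermediate should give the E-alkenyl iodide, strongly favoured for a conjugated α-methyl enal; the medium is neither basic nor acidic, so C6' is safe.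

Step 11
Reactants: 11 hydroxy diyne; 19 heptaenyl iodide
Product: 21 (3R,6'R)-7,8-didehydro-β,ε-caroten-3-ol, via alkenylalane 20 (not isolated)
Conditions: 11, AlMe3 (4 equiv), Cp2ZrCl2 (0.5 equiv), CH2Cl2, 0 °C to 23 °C; volatiles off in vacuo; then 19, ZnCl2 (0.5 equiv), Pd2(dba)3 (2.5 mol %), P(2-furyl)3 (10 mol %), THF, 23 °C, dark; aq. Rochelle salt
Reagents that add atoms: trimethylaluminium, C[Al](C)C
Why: Zr-catalysed methylalumination followed in the same flask by Pd/Zn-co-catalysed alkenyl–alkenyl Negishi coupling; the closest known reaction type is the methylalumination of terminal alkynes, conjugated enynes and diynes and the direct coupling of the resulting E-alkenylalanes with alkenyl iodides in all-E polyene synthesis. AlMe3 first turns the hydroxyl into OAlMe2 with loss of methane; the methylzirconocene–aluminate pair then adds CH3 and metal syn across the terminal C9≡C10 bond, CH3 to the internal carbon C9 and aluminium to C10, giving 20. The inner C7≡C8 bond is internal and screened by the 2,6,6-trimethylcyclohexenyl ring, so it should stay; this chemoselectivity and the methyl-to-C9 regiochemistry are the selectivities the step needs. After removal of excess AlMe3 the alkenyl group passes through zinc to palladium; oxidative addition of 19 and reductive elimination both go with retention, so C10–C11 forms with 9E from the syn addition and 11E from 19. No ring is closed and no stereocentre is created; C3 and C6' are spectators because no allyl anion, allyl cation or strong base is generated. Aqueous work-up frees the hydroxyl and gives 21 directly; no heat or iodine is applied after this point, since equilibration would favour 9Z.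

## Compound list

1 | ketoisophorone, 2,6,6-trimethylcyclohex-2-ene-1,4-dione | CC1=CC(=O)CC(C)(C)C1=O | starting material
2 | (6R)-levodione, (6R)-2,2,6-trimethylcyclohexane-1,4-dione | O=C1[C@H](C)CC(=O)CC1(C)C | intermediate
3 | (4R,6R)-actinol, (4R,6R)-4-hydroxy-2,2,6-trimethylcyclohexan-1-one | O=C1[C@H](C)C[C@@H](O)CC1(C)C | intermediate
4 | (4R,6R)-2,2,6-trimethyl-4-[(triethylsilyl)oxy]cyclohexan-1-one | O=C1[C@H](C)C[C@@H](O[Si](CC)(CC)CC)CC1(C)C | intermediate
5 | lithium (4R)-2,6,6-trimethyl-4-[(triethylsilyl)oxy]cyclohex-1-en-1-olate | [Li]OC1=C(C)C[C@@H](O[Si](CC)(CC)CC)CC1(C)C | intermediate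
6 | (4R)-2,6,6-trimethyl-4-[(triethylsilyl)oxy]cyclohex-1-en-1-yl trifluoromethanesulfonate | FC(F)(F)S(=O)(=O)OC1=C(C)C[C@@H](O[Si](CC)(CC)CC)CC1(C)C | intermediate
7 | 1,4-bis(trimethylsilyl)buta-1,3-diyne | C[Si](C)(C)C#CC#C[Si](C)(C)C | starting material
8 | lithium (trimethylsilyl)butadiynide | [Li]C#CC#C[Si](C)(C)C | intermediate
9 | bromo[(trimethylsilyl)butadiynyl]zinc | Br[Zn]C#CC#C[Si](C)(C)C | intermediate
10 | triethyl{[(1R)-3,5,5-trimethyl-4-[4-(trimethylsilyl)buta-1,3-diyn-1-yl]cyclohex-3-en-1-yl]oxy}silane | C[Si](C)(C)C#CC#CC1=C(C)C[C@@H](O[Si](CC)(CC)CC)CC1(C)C | intermediate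
11 | (1R)-4-(buta-1,3-diyn-1-yl)-3,5,5-trimethylcyclohex-3-en-1-ol | C#CC#CC1=C(C)C[C@@H](O)CC1(C)C | intermediate
12 | (R)-α-ionone, (3E)-4-[(1R)-2,6,6-trimethylcyclohex-2-en-1-yl]but-3-en-2-one | CC1=CCCC(C)(C)[C@H]1/C=C/C(C)=O | starting material
13 | (4E)-3-methyl-5-[(1R)-2,6,6-trimethylcyclohex-2-en-1-yl]penta-1,4-dien-3-ol, both C3 epimers | CC1=CCCC(C)(C)[C@H]1/C=C/C(C)(O)C=C | intermediate
14 | triphenyl{(2E,4E)-3-methyl-5-[(1R)-2,6,6-trimethylcyclohex-2-en-1-yl]penta-2,4-dien-1-yl}phosphonium bromide | CC1=CCCC(C)(C)[C@H]1/C=C/C(C)=C/C[P+](c1ccccc1)(c1ccccc1)c1ccccc1.[Br-] | intermediate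
15 | (2E,4E,6E)-2,7-dimethylocta-2,4,6-trienedial | O=C/C(C)=C/C=C/C=C(C)/C=O | starting material
16 | phosphorus ylide of 14, {(2E,4E)-3-methyl-5-[(1R)-2,6,6-trimethylcyclohex-2-en-1-yl]penta-2,4-dien-1-ylidene}triphenylphosphorane | CC1=CCCC(C)(C)[C@H]1/C=C/C(C)=C/C=P(c1ccccc1)(c1ccccc1)c1ccccc1 | intermediate
17 | (2E,4E,6E,10E,12E)-2,7,11-trimethyl-13-[(1R)-2,6,6-trimethylcyclohex-2-en-1-yl]trideca-2,4,6,8,10,12-hexaenal, mixture of 8E and 8Z | CC1=CCCC(C)(C)[C@H]1/C=C/C(C)=C/C=CC(/C)=C/C=C/C=C(C)/C=O | intermediate
18 | (2E,4E,6E,8E,10E,12E)-2,7,11-trimethyl-13-[(1R)-2,6,6-trimethylcyclohex-2-en-1-yl]trideca-2,4,6,8,10,12-hexaenal | CC1=CCCC(C)(C)[C@H]1/C=C/C(C)=C/C=C/C(C)=C/C=C/C=C(C)/C=O | intermediate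
19 | (1E,3E,5E,7E,9E,11E,13E)-1-iodo-3,8,12-trimethyl-14-[(1R)-2,6,6-trimethylcyclohex-2-en-1-yl]tetradeca-1,3,5,7,9,11,13-heptaene | CC1=CCCC(C)(C)[C@H]1/C=C/C(C)=C/C=C/C(C)=C/C=C/C=C(C)/C=C/I | intermediate
20 | {(1E)-4-[(4R)-4-(dimethylalumanyloxy)-2,6,6-trimethylcyclohex-1-en-1-yl]-2-methylbut-1-en-3-yn-1-yl}dimethylalumane | C[Al](C)/C=C(\C)C#CC1=C(C)C[C@@H](O[Al](C)C)CC1(C)C | intermediate
21 | (3R,6'R)-7,8-didehydro-β,ε-caroten-3-ol; (1R)-3,5,5-trimethyl-4-[(3E,5E,7E,9E,11E,13E,15E,17E)-3,7,12,16-tetramethyl-18-[(1R)-2,6,6-trimethylcyclohex-2-en-1-yl]octadeca-3,5,7,9,11,13,15,17-octaen-1-yn-1-yl]cyclohex-3-en-1-ol | CC1=CCCC(C)(C)[C@H]1/C=C/C(C)=C/C=C/C(C)=C/C=C/C=C(C)/C=C/C=C(\C)C#CC1=C(C)C[C@@H](O)CC1(C)C | target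

## Step count and risks

Total: 11 steps. Longest linear sequence: 6 steps (steps 1, 2, 3, 4, 5, 11, or steps 6, 7, 8, 9, 10, 11).

**Step 11 (key step).** The most likely failure is at the coupling stage. Heptaenyl iodide 19 may decompose in contact with residual methylaluminium species, which are Lewis acidic, and a methyl group may be transferred to palladium in competition with the alkenyl group. A lesser risk is metalation of the acidic diyne C–H in place of carbometalation. The fallback sets out from 11 and 18 and comes back at 21, with reversed polarity and two isolable partners. Diyne 11 is methylaluminated as before, but the alane is quenched with I2 to give (1R)-4-[(3E)-4-iodo-3-methylbut-3-en-1-yn-1-yl]-3,5,5-trimethylcyclohex-3-en-1-ol F1. Aldehyde 18 is treated with Cl2CHBpin, CrCl2 and LiI to give the E-alkenyl boronate 4,4,5,5-tetramethyl-2-[(1E,3E,5E,7E,9E,11E,13E)-3,8,12-trimethyl-14-[(1R)-2,6,6-trimethylcyclohex-2-en-1-yl]tetradeca-1,3,5,7,9,11,13-heptaen-1-yl]-1,3,2-dioxaborolane F2. Suzuki–Miyaura coupling of F1 with F2 (PdCl2(dppf), K3PO4, THF/H2O, 23 °C, dark) should give 21 with retention at both carbons, and the polyene never meets an aluminium reagent.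

**Step 10.** Incomplete E selectivity in the elimination would put an 11Z unit into the chain that cannot be corrected after step 11. The long polyenyl iodide may also lose iodine under light. The fallback sets out from 18 and comes back at 19. Colvin homologation with LiC(N2)SiMe3 (THF, −78 °C to 23 °C) gives the terminal enyne (6R)-1,5,5-trimethyl-6-[(1E,3E,5E,7E,9E,11E)-3,7,12-trimethyltetradeca-1,3,5,7,9,11-hexaen-13-yn-1-yl]cyclohex-1-ene F3. Hydrozirconation with Cp2Zr(H)Cl gives chlorobis(cyclopentadienyl)[(1E,3E,5E,7E,9E,11E,13E)-3,8,12-trimethyl-14-[(1R)-2,6,6-trimethylcyclohex-2-en-1-yl]tetradeca-1,3,5,7,9,11,13-heptaen-1-yl]zirconium F4, which is not isolated. Treatment of F4 with I2 gives 19, whose E geometry follows from syn addition and retention.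

**Step 4.** Oxidative addition at the hindered tetrasubstituted triflate may be slow, so that the diynylzinc reagent homocouples or oligomerises before it is consumed. The fallback sets out from 6 and comes back at 11, building the diyne in two stages. Sonogashira coupling of 6 with ethynyltrimethylsilane (Pd(PPh3)4, CuI, Et3N) gives triethyl{[(1R)-3,5,5-trimethyl-4-[(trimethylsilyl)ethynyl]cyclohex-3-en-1-yl]oxy}silane F5. K2CO3 in MeOH gives triethyl{[(1R)-4-ethynyl-3,5,5-trimethylcyclohex-3-en-1-yl]oxy}silane F6. Cadiot–Chodkiewicz coupling with (bromoethynyl)triisopropylsilane (CuCl, NH2OH·HCl, n-BuNH2) gives triethyl{[(1R)-3,5,5-trimethyl-4-[4-(triisopropylsilyl)buta-1,3-diyn-1-yl]cyclohex-3-en-1-yl]oxy}silane F7. Bu4NF then gives 11.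

**Step 1.** The two reductions may run in the wrong order (carbonyl reduction of 1 before C=C reduction), or hydride delivery to C4 may not be fully face-selective, which would lower the purity at C3. The fallback sets out from 1 and comes back at enolate 5, using a metal catalyst for the carbinol and the convergence at C6. Ru-catalysed asymmetric transfer hydrogenation of the C4 carbonyl of 1 (RuCl(p-cymene)(TsDPEN) of the hand that gives the S alcohol, 2-propanol) gives (4S)-4-hydroxy-2,6,6-trimethylcyclohex-2-en-1-one F8. Hydrogenation of the C=C bond (H2, Rh/Al2O3, EtOAc) gives 3 together with its epimer (4R,6S)-4-hydroxy-2,2,6-trimethylcyclohexan-1-one F9. Silylation as in step 2 gives 4 together with (4R,6S)-2,2,6-trimethyl-4-[(triethylsilyl)oxy]cyclohexan-1-one F10. Both give the same enolate 5 under the conditions of step 3.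

## Further compounds

F1 | step 11 | (1R)-4-[(3E)-4-iodo-3-methylbut-3-en-1-yn-1-yl]-3,5,5-trimethylcyclohex-3-en-1-ol | I/C=C(\C)C#CC1=C(C)C[C@@H](O)CC1(C)C
F2 | step 11 | 4,4,5,5-tetramethyl-2-[(1E,3E,5E,7E,9E,11E,13E)-3,8,12-trimethyl-14-[(1R)-2,6,6-trimethylcyclohex-2-en-1-yl]tetradeca-1,3,5,7,9,11,13-heptaen-1-yl]-1,3,2-dioxaborolane | CC1=CCCC(C)(C)[C@H]1/C=C/C(C)=C/C=C/C(C)=C/C=C/C=C(C)/C=C/B1OC(C)(C)C(C)(C)O1
F3 | step 10 | (6R)-1,5,5-trimethyl-6-[(1E,3E,5E,7E,9E,11E)-3,7,12-trimethyltetradeca-1,3,5,7,9,11-hexaen-13-yn-1-yl]cyclohex-1-ene | CC1=CCCC(C)(C)[C@H]1/C=C/C(C)=C/C=C/C(C)=C/C=C/C=C(C)/C#C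
F4 | step 10 | chlorobis(cyclopentadienyl)[(1E,3E,5E,7E,9E,11E,13E)-3,8,12-trimethyl-14-[(1R)-2,6,6-trimethylcyclohex-2-en-1-yl]tetradeca-1,3,5,7,9,11,13-heptaen-1-yl]zirconium | CC1=CCCC(C)(C)[C@H]1/C=C/C(C)=C/C=C/C(C)=C/C=C/C=C(C)/C=C/[Zr](Cl)(C1C=CC=C1)C1C=CC=C1
F5 | step 4 | triethyl{[(1R)-3,5,5-trimethyl-4-[(trimethylsilyl)ethynyl]cyclohex-3-en-1-yl]oxy}silane | C[Si](C)(C)C#CC1=C(C)C[C@@H](O[Si](CC)(CC)CC)CC1(C)C
F6 | step 4 | triethyl{[(1R)-4-ethynyl-3,5,5-trimethylcyclohex-3-en-1-yl]oxy}silane | C#CC1=C(C)C[C@@H](O[Si](CC)(CC)CC)CC1(C)C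
F7 | step 4 | triethyl{[(1R)-3,5,5-trimethyl-4-[4-(triisopropylsilyl)buta-1,3-diyn-1-yl]cyclohex-3-en-1-yl]oxy}silane | CC(C)[Si](C(C)C)(C(C)C)C#CC#CC1=C(C)C[C@@H](O[Si](CC)(CC)CC)CC1(C)C
F8 | step 1 | (4S)-4-hydroxy-2,6,6-trimethylcyclohex-2-en-1-one | O=C1C(C)=C[C@@H](O)CC1(C)C
F9 | step 1 | (4R,6S)-4-hydroxy-2,2,6-trimethylcyclohexan-1-one | O=C1[C@@H](C)C[C@@H](O)CC1(C)C
F10 | step 1 | (4R,6S)-2,2,6-trimethyl-4-[(triethylsilyl)oxy]cyclohexan-1-one | O=C1[C@@H](C)C[C@@H](O[Si](CC)(CC)CC)CC1(C)C
A1 | alternative 1 | {(2E)-5-[(4R)-4-hydroxy-2,6,6-trimethylcyclohex-1-en-1-yl]-3-methylpent-2-en-4-yn-1-yl}triphenylphosphonium bromide | c1ccccc1[P+](c1ccccc1)(c1ccccc1)C/C=C(\C)C#CC1=C(C)C[C@@H](O)CC1(C)C.[Br-]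
A2 | alternative 2 | (2E)-3-methyl-5-[(4R)-2,6,6-trimethyl-4-[(triethylsilyl)oxy]cyclohex-1-en-1-yl]pent-2-en-4-yn-1-ol | OC/C=C(\C)C#CC1=C(C)C[C@@H](O[Si](CC)(CC)CC)CC1(C)C
A3 | alternative 2 | (2E)-3-methyl-5-[(4R)-2,6,6-trimethyl-4-[(triethylsilyl)oxy]cyclohex-1-en-1-yl]pent-2-en-4-ynal | O=C/C=C(\C)C#CC1=C(C)C[C@@H](O[Si](CC)(CC)CC)CC1(C)C
A4 | alternative 2 | diethyl {(2E,4E,6E,8E,10E,12E)-2,7,11-trimethyl-13-[(1R)-2,6,6-trimethylcyclohex-2-en-1-yl]trideca-2,4,6,8,10,12-hexaen-1-yl}phosphonate | CC1=CCCC(C)(C)[C@H]1/C=C/C(C)=C/C=C/C(C)=C/C=C/C=C(C)/CP(=O)(OCC)OCC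
A5 | alternative 3 | unsymmetrical C40 bis-allylic sulfone bridging C15 and C15' | CC1=CCCC(C)(C)[C@H]1/C=C/C(C)=C/C=C/C(C)=C/CS(=O)(=O)C/C=C(C)/C=C/C=C(\C)C#CC1=C(C)C[C@@H](O)CC1(C)C
A6 | alternative 3 | (6R)-6-[(1E,3E,5E,7E)-9-bromo-3,7-dimethylnona-1,3,5,7-tetraen-1-yl]-1,5,5-trimethylcyclohex-1-ene | CC1=CCCC(C)(C)[C@H]1/C=C/C(C)=C/C=C/C(C)=C/CBr
A7 | alternative 3 | (1R)-4-[(3E,5E,7E)-3,7-dimethyl-9-sulfanylnona-3,5,7-trien-1-yn-1-yl]-3,5,5-trimethylcyclohex-3-en-1-ol | SC/C=C(C)/C=C/C=C(\C)C#CC1=C(C)C[C@@H](O)CC1(C)C
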